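## Structural features

The target is a (2S)-flavanone. Ring A is a fully substituted phloroglucinol nucleus with oxygen on C5, C7 and C8a; ring C is the dihydropyranone (O1, C2, C3, C4) fused to ring A through C4a and C8a; ring B is a 4-hydroxy-2-methoxyphenyl group on C2. C8 carries a hydrated lavandulyl chain: the C1'' methylene, the (R) stereocentre C2'' with an isopropenyl group, and a CH2CH2C(CH3)2OH arm. The two stereocentres are five bonds apart (C2–O1–C8a–C8–C1''–C2''), so neither can direct the other; each is set on its own, and the C2 epimers are diastereomers. Fragile groups: C2 epimerises by retro-oxa-Michael opening to the chalcone under base, and by ionisation of the benzylic C2–O1 bond under acid (helped by the 2',4'-dioxygenated ring B). The isopropenyl group and the tertiary alcohol ionise in acid and can cyclise onto O7 (chroman) or onto each other (tetrahydropyran), and the electron-rich ring A is easily over-substituted. The real difficulty is ring A: six different substituents, the chain on C8 and not C6, next to a labile C2 centre. The key step exploits the fact that O1 and C4 of ring C sit on the adjacent ring A carbons C8a and C4a. These are the two carbons of an aryne polarised by the C5 oxygen, so ring C can be delivered as one chiral three-carbon piece with C2 already in place.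

## Logic of the disconnections

**24 to 23.** The four O–CH2 acetal bonds on O5, O7, O4' and the tertiary side-chain oxygen are cut. All four hydroxyls would protonate an aryl anion or add to an aryne, so they are masked as one fluoride-inert group, which leaves a single last step. The forward step must avoid Brønsted acid strong enough to protonate the isopropenyl group or ionise C2–O1, hence a buffered silyl triflate exchange.

**23 to 16 and 20.** The O1–C8a and C4–C4a bonds are cut. Both end on adjacent ring A carbons, so ring A becomes an aryne (from 16) and ring C a three-carbon alkoxide/ester unit (20) that already carries C2. This gives two fragments of similar size, avoids any chalcone, and fixes the 6/8 regiochemistry by where silicon and triflate sit. The forward step needs alkoxide addition at C8a, acyl capture of the C4a anion faster than its protonation, and a low base load on the product.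

**20 to 19, 18 and 17.** The C2–H bond (hydride), the C3–CO2Me bond (Claisen acylation) and the O4' acetal are cut. A β-keto ester is the standard substrate for catalytic asymmetric reduction, so C2 comes from a catalyst and a commercial acetophenone. The reduction must be highly face-selective on an ortho-methoxy aryl ketone and must not ionise the electron-rich benzylic alcohol.

**16 to 14 and 8 (through 15).** The C8–C1'' bond is cut. It is an aryl–alkyl bond next to, but not at, the stereocentre, so the cut separates an achiral arene from a small chiral iodide, and the halogen position defines C8. The coupling must occur at a carbon flanked on both sides, in the presence of an aryl triflate, and without fluoride.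

**14 to 11, 10 and 9.** The C4a–Si and O–S bonds (retro-Brook and triflation), the two C–Br bonds and two O–acetal bonds are cut. The oxygen left free in 10 becomes O1; its two ortho positions are equivalent, so double ortho-bromination and exchange of one bromine leave no regiochemical choice. Bromination must go ortho to the hydroxyl and not between the acetals, and the protection of 9 is statistical.

**8 to 7, 6, 5 and 4.** These are functional group changes: tertiary O–acetal, C–I, epoxide C–O/C–H, and the acyl carbon to CH2. The tertiary alcohol is traced to the trisubstituted alkene of a prenyl group (the more nucleophilic of the two alkenes) and the iodide to the acyl carbon. Epoxidation must tell the two alkenes apart, and hydride must open the epoxide at its secondary carbon.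

**4 to 3, 1 and 2.** The C2''–C3'' bond and the N–acyl bond are cut. At this oxidation level C2'' is α to a carbonyl, so auxiliary-controlled enolate alkylation sets it, and the isopropenyl group arises by deconjugation of the senecioyl unit of 2. This reduces the chain to a five-carbon acid chloride, the auxiliary 1 and a prenyl electrophile. The forward step needs α- (not γ-) alkylation and high face selectivity.

## Other disconnections considered

**Alternative 1:** The cut is the C1''–C2'' bond. Base would release an ortho-quinone methide from sulfone A1; the enamine of aldehyde A2 with a diarylprolinol silyl ether would add to its CH2, and the phenol oxygen would close onto the aldehyde carbon to give chroman-2-ol A3 with C2'' set by the catalyst.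
- In its favour: C2'' is set catalytically without an auxiliary, which is better than the chosen plan. No cross-coupling at a hindered ring carbon is needed. The lactol oxygen is set apart from the two acetal oxygens, so ring A is differentiated without a statistical protection, also better.
- Against it here: the lactol carbon must still become the isopropenyl group (methyl addition, oxidation, methylenation) through a methyl ketone whose α-carbon is C2'', so the new centre is exposed to enolisation. The step does nothing for ring C or C2, and ring A then has no handle at C4a.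
- Comparison: on structure it solves the chain but leaves the flavanone core open, whereas the chosen plan closes ring C with C2 preset. On mechanism it rests on established aminocatalysis and is the better of the two in precedent. On step economy the processing of A3 plus a later annulation should make it longer.

**Alternative 2:** The cut is through ring A at C8a–C8 and C7–C6. Heating siloxyalkyne A4 with cyclobutenone A5 (electrocyclic opening to a vinylketene, [2+2] addition to the ynol ether, ring opening, 6π closure) would give phenol A6.
- In its favour: ring A regiochemistry is complete by construction, with three differentiated oxygens and the chain on C8; this is better than the statistical bis-acetal and ortho-bromination of the chosen plan. Limonene could supply A4 with no loss of carbon, because the aldehyde carbon of the cleaved terpene becomes C8, a better use of the chiral pool.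
- Against it here: A4 needs an ester-to-ynol-ether homologation. The vinylketene is generated hot next to an isopropenyl group. C4a is left as C–H, so acylation and the whole of ring C with C2 remain, most likely via a chalcone on which C2 is set late. Three orthogonal oxygen groups must be managed.
- Comparison: on ring A it is the equal or the better; on ring C and C2 the chosen plan is more direct. On mechanism it is a known pericyclic cascade against a new annulation. On step economy it should be longer, since it replaces four steps of the chosen plan and leaves the annulation undone.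

**Alternative 3:** The cut is C2–C3. A chiral dirhodium tetracarboxylate such as Rh2(PTTL)4, of the handedness that delivers the (2S) flavanone, would decompose diazomethyl ketone A7, and the rhodium carbene would insert into a benzylic C–H bond of the ortho benzyl ether to give A8, creating C2.
- In its favour: ring C closes and C2 is set in one catalytic step. The O1–C2 bond comes from a simple O-benzylation. As in the chosen plan the product is one deprotection from the target (equal). The all-silyl protection allows a fluoride deprotection with no acetal cleavage next to the acid-sensitive chain (better).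
- Against it here: an acceptor-only carbene has several outlets. Attack on O1 gives an oxonium ylide and a [1,2]-benzyl shift to a 2-benzylbenzofuran-3-one. Cyclopropanation of the isopropenyl group, addition to the electron-rich ring B, and the less favoured six-membered insertion geometry all compete. Enantiocontrol for such carbenes is uncertain, and any shortfall gives diastereomers. A7 needs a doubly ortho-substituted benzoic acid and diazomethane.
- Comparison: on structure the same ring is closed. On mechanism the chosen plan brings C2 in from a reliable ketone reduction and has no C–H site selection to control. On step economy the two are about equal.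

Key step: step 14

Remark on the chemistry: cleaving the ring of (R)-limonene would give the right C2'' configuration but a CH2–CHO arm where the chain needs a single methylene. One carbon would have to be excised next to the isopropenyl group, so the route builds C2'' by auxiliary-controlled alkylation and uses no terpene. The structures of the two key-step partners and of the key-step product were checked against the target (2S, 2''R) and are used unchanged. The alcohol partner enters the key step as its trimethylsilyl ether.

## Route

Step 1
Reactants: 1 (S)-4-benzyloxazolidin-2-one; 2 3-methylbut-2-enoyl chloride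
Product: 3 (S)-4-benzyl-3-(3-methylbut-2-enoyl)oxazolidin-2-one
Conditions: n-BuLi, THF, −78 °C; then 2, −78 to 0 °C
Reagents that add atoms: none
Why: N-acylation of the lithiated oxazolidinone by the acid chloride (standard imide formation for Evans auxiliaries); the low temperature keeps the enoyl unit conjugated.

Step 2
Reactants: 3 (S)-4-benzyl-3-(3-methylbut-2-enoyl)oxazolidin-2-one
Product: 4 (S)-4-benzyl-3-[(2S)-5-methyl-2-(prop-1-en-2-yl)hex-4-enoyl]oxazolidin-2-one
Conditions: NaN(SiMe3)2, THF, −78 °C; prenyl bromide, −78 to −40 °C
Reagents that add atoms: prenyl bromide (1-bromo-3-methylbut-2-ene), CC(C)=CCBr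
Why: γ-Deprotonation gives the chelated sodium dienolate, which alkylates at the α-carbon (deconjugative Evans asymmetric alkylation) and so creates the isopropenyl group. The benzyl group of the auxiliary blocks one face, so the allylic bromide should enter anti to it and set the (2S) centre that becomes C2''.

Step 3
Reactants: 4 (S)-4-benzyl-3-[(2S)-5-methyl-2-(prop-1-en-2-yl)hex-4-enoyl]oxazolidin-2-one
Product: 5 (S)-4-benzyl-3-[(2S)-3-(3,3-dimethyloxiran-2-yl)-2-(prop-1-en-2-yl)propanoyl]oxazolidin-2-one (both epimers at the oxirane CH)
Conditions: mCPBA (1 equiv), NaHCO3, CH2Cl2, −20 to 0 °C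
Reagents that add atoms: mCPBA (3-chloroperoxybenzoic acid), OOC(=O)c1cccc(Cl)c1
Why: Prilezhaev epoxidation; the trisubstituted alkene is the more nucleophilic, and the 1,1-disubstituted isopropenyl group is further deactivated by the adjacent imide carbonyl. The new oxirane centre is formed unselectively and is erased in step 4.

Step 4
Reactants: 5 (S)-4-benzyl-3-[(2S)-3-(3,3-dimethyloxiran-2-yl)-2-(prop-1-en-2-yl)propanoyl]oxazolidin-2-one
Product: 6 (2S)-5-methyl-2-(prop-1-en-2-yl)hexane-1,5-diol
Conditions: LiAlH4, THF, 0 °C to rt; Rochelle salt work-up
Reagents that add atoms: none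
Why: Hydride cleaves the imide to the primary alcohol and opens the trisubstituted epoxide by SN2 attack at its secondary carbon, which gives the tertiary alcohol. Imide reduction is faster than enolisation, so C2 should keep its configuration, and the auxiliary is recovered.

Step 5
Reactants: 6 (2S)-5-methyl-2-(prop-1-en-2-yl)hexane-1,5-diol
Product: 7 (5S)-6-iodo-2-methyl-5-(prop-1-en-2-yl)hexan-2-ol
Conditions: I2, PPh3, imidazole, CH2Cl2, 0 °C
Reagents that add atoms: iodine, II
Why: Appel-type iodination by SN2 displacement of the primary alkoxyphosphonium; the tertiary alcohol does not react at this temperature and the stereocentre is not involved.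

Step 6
Reactants: 7 (5S)-6-iodo-2-methyl-5-(prop-1-en-2-yl)hexan-2-ol
Product: 8 (2S)-1-iodo-5-(methoxymethoxy)-5-methyl-2-(prop-1-en-2-yl)hexane
Conditions: MOMCl, i-Pr2NEt, n-Bu4NI (cat.), CH2Cl2, 0 to 40 °C
Reagents that add atoms: chloromethyl methyl ether, COCCl
Why: Acetal formation by O-alkylation of the tertiary alcohol with the α-chloro ether, iodide catalysis helping the hindered hydroxyl; the acetal is inert to zinc, palladium and fluoride.

Step 7
Reactants: 9 phloroglucinol (benzene-1,3,5-triol)
Product: 10 3,5-bis(methoxymethoxy)phenol
Conditions: MOMCl (2 equiv), i-Pr2NEt, DMF, 0 °C to rt; chromatographic separation from the mono- and tris-ethers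
Reagents that add atoms: chloromethyl methyl ether, COCCl
Why: Statistical O-alkylation of three equivalent hydroxyls with a hard electrophile; the single free hydroxyl marks the oxygen that becomes O1.

Step 8
Reactants: 10 3,5-bis(methoxymethoxy)phenol
Product: 11 2,6-dibromo-3,5-bis(methoxymethoxy)phenol
Conditions: Br2 (2 equiv), t-BuNH2, toluene/CH2Cl2, −78 °C to rt
Reagents that add atoms: bromine, BrBr
Why: Ortho-selective bromination of a phenol by the bromine/tert-butylamine reagent, which delivers bromine to both positions next to the hydrogen-bonded hydroxyl and should leave the position between the two acetals untouched; the amine takes up HBr so the acetals survive.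

Step 9
Reactants: 11 2,6-dibromo-3,5-bis(methoxymethoxy)phenol
Product: 14 2-bromo-3,5-bis(methoxymethoxy)-6-(trimethylsilyl)phenyl trifluoromethanesulfonate, via aryl silyl ether 12 (not isolated), via lithium phenolate 13 (not isolated)
Conditions: (Me3Si)2NH, THF, 65 °C, then evaporation; n-BuLi (1 equiv), THF, −78 °C; Tf2O, −78 to 0 °C
Reagents that add atoms: hexamethyldisilazane, C[Si](C)(C)N[Si](C)(C)C; trifluoromethanesulfonic anhydride, O=S(=O)(OS(=O)(=O)C(F)(F)F)C(F)(F)F
Why: O-silylation, bromine–lithium exchange and 1,3 O-to-C silyl shift (retro-Brook rearrangement) give the ortho-silyl phenolate, which is triflated; this is the standard entry to ortho-silylaryl triflates. The two bromines are equivalent, so the single exchange raises no regiochemical question.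

Step 10
Reactants: 8 (2S)-1-iodo-5-(methoxymethoxy)-5-methyl-2-(prop-1-en-2-yl)hexane; 14 2-bromo-3,5-bis(methoxymethoxy)-6-(trimethylsilyl)phenyl trifluoromethanesulfonate
Product: 16 2-[(2R)-5-(methoxymethoxy)-5-methyl-2-(prop-1-en-2-yl)hexyl]-3,5-bis(methoxymethoxy)-6-(trimethylsilyl)phenyl trifluoromethanesulfonate, via alkylzinc iodide 15 (not isolated)
Conditions: 8, Zn (I2-activated), DMA, 40 °C, solution decanted from excess Zn; then 14, Pd(OAc)2, SPhos, THF/DMA, 45 °C
Reagents that add atoms: none
Why: Zinc insertion into the primary C–I bond and Negishi coupling with a bulky biarylphosphine, which is suited to aryl halides flanked on both sides. Oxidative addition should prefer C–Br over the triflate shielded by SiMe3, the medium contains no fluoride so the silyl triflate is spared, and the stereocentre β to zinc is not touched.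

Step 11
Reactants: 17 1-(4-hydroxy-2-methoxyphenyl)ethanone
Product: 18 1-[2-methoxy-4-(methoxymethoxy)phenyl]ethanone
Conditions: MOMCl, i-Pr2NEt, CH2Cl2, 0 °C to rt
Reagents that add atoms: chloromethyl methyl ether, COCCl
Why: O-alkylation of the acidic para-acyl phenol; the acetal matches those on ring A for a single final unmasking.

Step 12
Reactants: 18 1-[2-methoxy-4-(methoxymethoxy)phenyl]ethanone
Product: 19 methyl 3-[2-methoxy-4-(methoxymethoxy)phenyl]-3-oxopropanoate
Conditions: NaH, (MeO)2CO, THF, 65 °C; AcOH quench
Reagents that add atoms: dimethyl carbonate, COC(=O)OC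
Why: Claisen-type C-acylation of the ketone enolate with the carbonate, driven by deprotonation of the β-keto ester formed.

Step 13
Reactants: 19 methyl 3-[2-methoxy-4-(methoxymethoxy)phenyl]-3-oxopropanoate
Product: 20 methyl (3S)-3-hydroxy-3-[2-methoxy-4-(methoxymethoxy)phenyl]propanoate
Conditions: RuCl[(S,S)-TsDPEN](p-cymene) (cat.), HCO2H/Et3N (amine-rich), DMF, rt
Reagents that add atoms: none
Why: Noyori asymmetric transfer hydrogenation of an aryl ketone; by analogy with aryl alkyl ketones the (S,S) catalyst should deliver hydride to the face that gives the (S) alcohol (aryl group held by the arene ligand), and this sets C2. The buffered, room-temperature medium is chosen to spare the acetal and the electron-rich benzylic alcohol.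

Step 14
Reactants: 16 2-[(2R)-5-(methoxymethoxy)-5-methyl-2-(prop-1-en-2-yl)hexyl]-3,5-bis(methoxymethoxy)-6-(trimethylsilyl)phenyl trifluoromethanesulfonate; 20 methyl (3S)-3-hydroxy-3-[2-methoxy-4-(methoxymethoxy)phenyl]propanoate
Product: 23 (2S)-2-[2-methoxy-4-(methoxymethoxy)phenyl]-8-[(2R)-5-(methoxymethoxy)-5-methyl-2-(prop-1-en-2-yl)hexyl]-5,7-bis(methoxymethoxy)chroman-4-one, via silyl ether 21 (not isolated), via aryne 22 (not isolated)
Conditions: 20 (1.4 equiv), Me3SiNMe2, THF, rt, then evaporation; 16 (1 equiv), KF (1.2 to 2.5 equiv), 18-crown-6, THF, 0 °C to rt; pH 7 buffer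
Reagents that add atoms: none
Why: Proposed new method: fluoride attacks the SiMe3 group of 16 and expels triflate to give aryne 22, and likewise frees the alkoxide of 21; the alkoxide adds to C8a, the aryne carbon remote from the C5 oxygen, so the carbanion develops at C4a next to that inductively withdrawing oxygen, and this carbanion attacks the ester carbonyl with loss of methoxide, forming O1–C8a and C4–C4a in one operation. The closest known reaction type is the fluoride-induced annulation of arynes from ortho-silylaryl triflates with methyl salicylates (to xanthones) and with β-amino esters; an aliphatic β-oxido ester has not been used in this way. Ring C closes in the 6-exo-trig mode by the acyl substitution. No stereocentre is created: C2 comes from 20 and should keep its (S) configuration because its C–O bond is never broken, and C2'' is remote. Regioselectivity in the aryne addition rests on the polarisation of the aryne by the C5 acetal oxygen, which should outweigh the steric bias of the C8 methylene; acyl capture over protonation of the C4a anion is favoured by the absence of any O–H or N–H donor, the alcohol being introduced as its silyl ether. The two silyl groups take up fluoride and the liberated methoxide (as Me3SiF and Me3SiOMe, the methoxide attacking the silicon of 16 or 21), so about one equivalent of fluoride suffices and the base-labile chromanone is not left with stoichiometric alkoxide, which limits enolisation at C3, retro-oxa-Michael opening and epimerisation at C2. THF is used because acetonitrile can protonate aryl anions, and the low temperature disfavours retro-aldol cleavage of the alkoxide.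

Step 15
Reactants: 23 (2S)-2-[2-methoxy-4-(methoxymethoxy)phenyl]-8-[(2R)-5-(methoxymethoxy)-5-methyl-2-(prop-1-en-2-yl)hexyl]-5,7-bis(methoxymethoxy)chroman-4-one
Product: 24 (2S)-5,7-dihydroxy-8-[(2R)-5-hydroxy-5-methyl-2-(prop-1-en-2-yl)hexyl]-2-(4-hydroxy-2-methoxyphenyl)chroman-4-one
Conditions: TMSOTf, 2,2'-bipyridyl, MeCN, 0 °C to rt; then H2O, rt
Reagents that add atoms: none
Why: Silyl triflate/bipyridyl cleavage of methoxymethyl ethers: the aryl acetals are exchanged for labile aryl silyl ethers and the tertiary acetal for a pyridinium acetal, and all are hydrolysed by water. The medium is buffered by the bipyridyl and holds no free Brønsted acid, so the isopropenyl group, the tertiary alcohol and the C2–O1 bond should survive.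

## Compound list

1 | (S)-4-benzyloxazolidin-2-one | O=C1N[C@@H](Cc2ccccc2)CO1 | starting material
2 | 3-methylbut-2-enoyl chloride | CC(C)=CC(=O)Cl | starting material
3 | (S)-4-benzyl-3-(3-methylbut-2-enoyl)oxazolidin-2-one | CC(C)=CC(=O)N1C(=O)OC[C@@H]1Cc1ccccc1 | intermediate
4 | (S)-4-benzyl-3-[(2S)-5-methyl-2-(prop-1-en-2-yl)hex-4-enoyl]oxazolidin-2-one | C=C(C)[C@H](CC=C(C)C)C(=O)N1C(=O)OC[C@@H]1Cc1ccccc1 | intermediate
5 | (S)-4-benzyl-3-[(2S)-3-(3,3-dimethyloxiran-2-yl)-2-(prop-1-en-2-yl)propanoyl]oxazolidin-2-one, both epimers at the oxirane CH | C=C(C)[C@H](CC1OC1(C)C)C(=O)N1C(=O)OC[C@@H]1Cc1ccccc1 | intermediate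
6 | (2S)-5-methyl-2-(prop-1-en-2-yl)hexane-1,5-diol | C=C(C)[C@H](CCC(C)(C)O)CO | intermediate
7 | (5S)-6-iodo-2-methyl-5-(prop-1-en-2-yl)hexan-2-ol | C=C(C)[C@H](CCC(C)(C)O)CI | intermediate
8 | (2S)-1-iodo-5-(methoxymethoxy)-5-methyl-2-(prop-1-en-2-yl)hexane | C=C(C)[C@H](CCC(C)(C)OCOC)CI | intermediate
9 | phloroglucinol (benzene-1,3,5-triol) | Oc1cc(O)cc(O)c1 | starting material
10 | 3,5-bis(methoxymethoxy)phenol | COCOc1cc(O)cc(OCOC)c1 | intermediate
11 | 2,6-dibromo-3,5-bis(methoxymethoxy)phenol | COCOc1cc(OCOC)c(Br)c(O)c1Br | intermediate
12 | [2,6-dibromo-3,5-bis(methoxymethoxy)phenoxy]trimethylsilane | COCOc1cc(OCOC)c(Br)c(O[Si](C)(C)C)c1Br | intermediate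
13 | lithium 2-bromo-3,5-bis(methoxymethoxy)-6-(trimethylsilyl)phenolate | [Li+].COCOc1cc(OCOC)c([Si](C)(C)C)c([O-])c1Br | intermediate
14 | 2-bromo-3,5-bis(methoxymethoxy)-6-(trimethylsilyl)phenyl trifluoromethanesulfonate | COCOc1cc(OCOC)c([Si](C)(C)C)c(OS(=O)(=O)C(F)(F)F)c1Br | intermediate
15 | [(2S)-5-(methoxymethoxy)-5-methyl-2-(prop-1-en-2-yl)hexyl]zinc iodide | C=C(C)[C@H](CCC(C)(C)OCOC)C[Zn]I | intermediate
16 | 2-[(2R)-5-(methoxymethoxy)-5-methyl-2-(prop-1-en-2-yl)hexyl]-3,5-bis(methoxymethoxy)-6-(trimethylsilyl)phenyl trifluoromethanesulfonate | C=C(C)[C@H](CCC(C)(C)OCOC)Cc1c(OCOC)cc(OCOC)c([Si](C)(C)C)c1OS(=O)(=O)C(F)(F)F | intermediate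
17 | 1-(4-hydroxy-2-methoxyphenyl)ethanone | CC(=O)c1ccc(O)cc1OC | starting material
18 | 1-[2-methoxy-4-(methoxymethoxy)phenyl]ethanone | CC(=O)c1ccc(OCOC)cc1OC | intermediate
19 | methyl 3-[2-methoxy-4-(methoxymethoxy)phenyl]-3-oxopropanoate | COC(=O)CC(=O)c1ccc(OCOC)cc1OC | intermediate
20 | methyl (3S)-3-hydroxy-3-[2-methoxy-4-(methoxymethoxy)phenyl]propanoate | O[C@H](c1ccc(OCOC)cc1OC)CC(=O)OC | intermediate
21 | methyl (3S)-3-[2-methoxy-4-(methoxymethoxy)phenyl]-3-(trimethylsilyloxy)propanoate | C[Si](C)(C)O[C@H](c1ccc(OCOC)cc1OC)CC(=O)OC | intermediate
22 | 3-[(2R)-5-(methoxymethoxy)-5-methyl-2-(prop-1-en-2-yl)hexyl]-4,6-bis(methoxymethoxy)benzyne (1,2-didehydrobenzene) | C=C(C)[C@H](CCC(C)(C)OCOC)CC1=C(OCOC)C=C(OCOC)C#C1 | intermediate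
23 | (2S)-2-[2-methoxy-4-(methoxymethoxy)phenyl]-8-[(2R)-5-(methoxymethoxy)-5-methyl-2-(prop-1-en-2-yl)hexyl]-5,7-bis(methoxymethoxy)chroman-4-one | C=C(C)[C@H](CCC(C)(C)OCOC)Cc1c(OCOC)cc(OCOC)c2c1O[C@H](c1ccc(OCOC)cc1OC)CC2=O | intermediate
24 | (2S)-5,7-dihydroxy-8-[(2R)-5-hydroxy-5-methyl-2-(prop-1-en-2-yl)hexyl]-2-(4-hydroxy-2-methoxyphenyl)chroman-4-one | C=C(C)[C@H](CCC(C)(C)O)Cc1c(O)cc(O)c2c1O[C@H](c1ccc(O)cc1OC)CC2=O | target

## Step count and least certain steps

Total: 15 steps. Longest linear sequence: 9 steps (steps 1 to 6, 10, 14, 15).

**Step 14 (key step).** The C4a carbanion may take a proton from the C3 methylene of its own chain, after which the ester enolate would expel the aryloxide and the ether would be lost. Addition may also occur in part at C4a instead of C8a, the alkoxide may fragment by retro-aldol, or the product may open to the chalcone and epimerise at C2. The fallback uses known chemistry, sets out from 16 and comes back at 23. Compound 16 is heated with acetic acid and CsF in THF; the aryne inserts into the C–O bond of the carboxylic acid (carboxylate at C8a, acyl at C4a) to give the ortho-hydroxyaryl methyl ketone F1. Claisen–Schmidt condensation of F1 with 2-methoxy-4-(methoxymethoxy)benzaldehyde F2 (made from commercial 4-hydroxy-2-methoxybenzaldehyde and MOMCl) under KOH in ethanol should give the 2'-hydroxychalcone F3. Oxa-Michael cyclisation of F3 (NaOAc, ethanol, reflux) should give 23 together with its C2 epimer F4. The two are diastereomers because of the fixed C2'' centre and would be separated by preparative chromatography, and F4 would be returned to the equilibrium through F3.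

**Step 10.** Oxidative addition at the doubly flanked C–Br bond may be slow, palladium may insert into the C–OTf bond, or the alkylpalladium may undergo β-hydride elimination. The fallback is a B-alkyl Suzuki–Miyaura coupling; it sets out from 8 and comes back at 16. Iodide 8 is lithiated with t-BuLi in ether at −78 °C and trapped with 9-methoxy-9-borabicyclo[3.3.1]nonane to give the lithium alkyl(methoxy)borate F8. F8 is then coupled with 14 using PdCl2(dppf) and aqueous K3PO4 in DMF/THF at room temperature; this is a different transmetalation manifold, with no fluoride present.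

**Step 8.** Bromination may go to the position between the two acetals, a third bromine may enter, or acetals may be lost to HBr. The fallback replaces electrophilic control by directed metalation; it sets out from 10 and comes back at 14. Phenol 10 and isopropyl isocyanate (Et3N) give the aryl N-isopropylcarbamate F5. After temporary N-silylation in the same flask (TMSOTf, TMEDA), ortho-lithiation with n-BuLi/TMEDA at −78 °C and quenching with TMSCl give the ortho-silyl carbamate F6. The same protocol with BrCF2CF2Br as electrophile gives the bromo silyl carbamate F7. Treatment of F7 with Et2NH and DBU in MeCN releases the phenolate (isocyanate loss), which is triflated in the same flask with PhNTf2 to give 14.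

**Step 15.** Cleavage of the hindered tertiary acetal may lag behind the aryl acetals. During the longer exposure the isopropenyl group may cyclise onto O7 or onto the tertiary oxygen, or the C2–O1 bond may ionise with epimerisation. The fallback changes the protecting group of the tertiary alcohol; it sets out from 7 and comes back at 24. Alcohol 7 with TESOTf and 2,6-lutidine gives the triethylsilyl ether F9. Zinc insertion as in step 10 gives the zinc reagent F10, and coupling with 14 gives the silyl triflate F11. The annulation of step 14 with 21 then proceeds through the aryne F12 to the flavanone F13. Dilute HCl in methanol/THF at room temperature then removes the triethylsilyl group and the three aryl acetals without having to cleave a tertiary acetal. The tertiary silyl ether is less secure than the acetal toward fluoride in the annulation, which is why it is not the first choice.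

## Further compounds

F1 | step 14 | 1-{2-hydroxy-3-[(2R)-5-(methoxymethoxy)-5-methyl-2-(prop-1-en-2-yl)hexyl]-4,6-bis(methoxymethoxy)phenyl}ethanone | C=C(C)[C@H](CCC(C)(C)OCOC)Cc1c(OCOC)cc(OCOC)c(C(C)=O)c1O
F2 | step 14 | 2-methoxy-4-(methoxymethoxy)benzaldehyde | COCOc1ccc(C=O)c(OC)c1
F3 | step 14 | (E)-1-{2-hydroxy-3-[(2R)-5-(methoxymethoxy)-5-methyl-2-(prop-1-en-2-yl)hexyl]-4,6-bis(methoxymethoxy)phenyl}-3-[2-methoxy-4-(methoxymethoxy)phenyl]prop-2-en-1-one | C=C(C)[C@H](CCC(C)(C)OCOC)Cc1c(OCOC)cc(OCOC)c(C(=O)/C=C/c2ccc(OCOC)cc2OC)c1O
F4 | step 14 | (2R)-2-[2-methoxy-4-(methoxymethoxy)phenyl]-8-[(2R)-5-(methoxymethoxy)-5-methyl-2-(prop-1-en-2-yl)hexyl]-5,7-bis(methoxymethoxy)chroman-4-one | C=C(C)[C@H](CCC(C)(C)OCOC)Cc1c(OCOC)cc(OCOC)c2c1O[C@@H](c1ccc(OCOC)cc1OC)CC2=O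
F5 | step 8 | 3,5-bis(methoxymethoxy)phenyl N-(propan-2-yl)carbamate | COCOc1cc(OCOC)cc(OC(=O)NC(C)C)c1
F6 | step 8 | 3,5-bis(methoxymethoxy)-2-(trimethylsilyl)phenyl N-(propan-2-yl)carbamate | COCOc1cc(OCOC)c([Si](C)(C)C)c(OC(=O)NC(C)C)c1
F7 | step 8 | 2-bromo-3,5-bis(methoxymethoxy)-6-(trimethylsilyl)phenyl N-(propan-2-yl)carbamate | COCOc1cc(OCOC)c([Si](C)(C)C)c(OC(=O)NC(C)C)c1Br
F8 | step 10 | lithium 9-methoxy-9-[(2S)-5-(methoxymethoxy)-5-methyl-2-(prop-1-en-2-yl)hexyl]-9-borabicyclo[3.3.1]nonan-9-uide | [Li+].C=C(C)[C@H](CCC(C)(C)OCOC)C[B-]1(OC)C2CCCC1CCC2
F9 | step 15 | triethyl{[(5S)-6-iodo-2-methyl-5-(prop-1-en-2-yl)hexan-2-yl]oxy}silane | C=C(C)[C@H](CCC(C)(C)O[Si](CC)(CC)CC)CI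
F10 | step 15 | [(2S)-5-methyl-2-(prop-1-en-2-yl)-5-(triethylsilyloxy)hexyl]zinc iodide | C=C(C)[C@H](CCC(C)(C)O[Si](CC)(CC)CC)C[Zn]I
F11 | step 15 | 3,5-bis(methoxymethoxy)-2-[(2R)-5-methyl-2-(prop-1-en-2-yl)-5-(triethylsilyloxy)hexyl]-6-(trimethylsilyl)phenyl trifluoromethanesulfonate | C=C(C)[C@H](CCC(C)(C)O[Si](CC)(CC)CC)Cc1c(OCOC)cc(OCOC)c([Si](C)(C)C)c1OS(=O)(=O)C(F)(F)F
F12 | step 15 | 4,6-bis(methoxymethoxy)-3-[(2R)-5-methyl-2-(prop-1-en-2-yl)-5-(triethylsilyloxy)hexyl]benzyne (1,2-didehydrobenzene) | C=C(C)[C@H](CCC(C)(C)O[Si](CC)(CC)CC)CC1=C(OCOC)C=C(OCOC)C#C1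
F13 | step 15 | (2S)-2-[2-methoxy-4-(methoxymethoxy)phenyl]-5,7-bis(methoxymethoxy)-8-[(2R)-5-methyl-2-(prop-1-en-2-yl)-5-(triethylsilyloxy)hexyl]chroman-4-one | C=C(C)[C@H](CCC(C)(C)O[Si](CC)(CC)CC)Cc1c(OCOC)cc(OCOC)c2c1O[C@H](c1ccc(OCOC)cc1OC)CC2=O
A1 | alternative 1 | 3,5-bis(methoxymethoxy)-2-[(phenylsulfonyl)methyl]phenol | COCOc1cc(O)c(CS(=O)(=O)c2ccccc2)c(OCOC)c1
A2 | alternative 1 | 5-methyl-5-(triethylsilyloxy)hexanal | CC[Si](CC)(CC)OC(C)(C)CCCC=O
A3 | alternative 1 | (3R)-5,7-bis(methoxymethoxy)-3-[3-methyl-3-(triethylsilyloxy)butyl]chroman-2-ol, anomeric mixture | OC1Oc2cc(OCOC)cc(OCOC)c2C[C@H]1CCC(C)(C)O[Si](CC)(CC)CC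
A4 | alternative 2 | triisopropyl{[(4R)-7-methyl-4-(prop-1-en-2-yl)-7-(triethylsilyloxy)oct-1-yn-1-yl]oxy}silane | C=C(C)[C@H](CCC(C)(C)O[Si](CC)(CC)CC)CC#CO[Si](C(C)C)(C(C)C)C(C)C
A5 | alternative 2 | 3-[2-(trimethylsilyl)ethoxy]cyclobut-2-en-1-one | O=C1C=C(OCC[Si](C)(C)C)C1
A6 | alternative 2 | 2-[(2R)-5-methyl-2-(prop-1-en-2-yl)-5-(triethylsilyloxy)hexyl]-3-(triisopropylsilyloxy)-5-[2-(trimethylsilyl)ethoxy]phenol | C=C(C)[C@H](CCC(C)(C)O[Si](CC)(CC)CC)Cc1c(O)cc(OCC[Si](C)(C)C)cc1O[Si](C(C)C)(C(C)C)C(C)C
A7 | alternative 3 | 2-diazo-1-{2-{[2-methoxy-4-(triisopropylsilyloxy)phenyl]methoxy}-3-[(2R)-5-methyl-2-(prop-1-en-2-yl)-5-(triethylsilyloxy)hexyl]-4,6-bis(triisopropylsilyloxy)phenyl}ethanone | C=C(C)[C@H](CCC(C)(C)O[Si](CC)(CC)CC)Cc1c(O[Si](C(C)C)(C(C)C)C(C)C)cc(O[Si](C(C)C)(C(C)C)C(C)C)c(C(=O)C=[N+]=[N-])c1OCc1ccc(O[Si](C(C)C)(C(C)C)C(C)C)cc1OC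
A8 | alternative 3 | (2S)-2-[2-methoxy-4-(triisopropylsilyloxy)phenyl]-8-[(2R)-5-methyl-2-(prop-1-en-2-yl)-5-(triethylsilyloxy)hexyl]-5,7-bis(triisopropylsilyloxy)chroman-4-one | C=C(C)[C@H](CCC(C)(C)O[Si](CC)(CC)CC)Cc1c(O[Si](C(C)C)(C(C)C)C(C)C)cc(O[Si](C(C)C)(C(C)C)C(C)C)c2c1O[C@H](c1ccc(O[Si](C(C)C)(C(C)C)C(C)C)cc1OC)CC2=O
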